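**Assumption:** the SMILES contains no stereocentre and the target is achiral, so no enantiocontrol is needed. The only stereo-element on the way is the E alkene of chalcone 8, which is removed in the last step.

## Retrosynthetic overview
1. The CH2CH2 link comes from saturating an (E)-chalcone. The chalcone comes from a Claisen-Schmidt union of a ring A methyl ketone (6-acetyl-5,7-dihydroxy-2,2-dimethylchroman) and a ring B aldehyde (4-hydroxy-3-prenylbenzaldehyde).
2. Key disconnection: the O1-C2 ether bond of the dihydropyran ring, leading back to 3-prenylphloroacetophenone. The OH para to the acetyl group closes in the Markovnikov sense onto the prenyl alkene.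
3. Both prenyl groups come from prenyl bromide by phenolate C-alkylation of 2,4,6-trihydroxyacetophenone and of 4-hydroxybenzaldehyde.
4. Ring order: rings A and B are bought. The dihydropyran ring (ring C) is the only ring made. It is closed before the union, while the ring B ortho-prenylphenol that could compete is not yet in the molecule.

## Route

Step 1
Reactants: 1 2,4,6-trihydroxyacetophenone; 2 prenyl bromide (1-bromo-3-methylbut-2-ene)
Product: 3 1-[2,4,6-trihydroxy-3-(3-methylbut-2-enyl)phenyl]ethanone
Conditions: KOH (1.0 equiv), 2 (0.9 equiv), H2O, 0 °C to rt, N2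
Reagents that add atoms: prenyl bromide, CC(C)=CCBr
Why: C-alkylation of the ambident phloroglucinolate (a vinylogous enolate) with an allylic bromide in water, where hydrogen bonding to oxygen steers the soft electrophile to carbon; C3 and C5 are equivalent, and the slight deficit of bromide limits double prenylation.

Step 2
Reactants: 3 1-[2,4,6-trihydroxy-3-(3-methylbut-2-enyl)phenyl]ethanone
Product: 4 1-(5,7-dihydroxy-2,2-dimethylchroman-6-yl)ethanone
Conditions: [N,N'-bis(3,5-di-tert-butylsalicylidene)-1,2-cyclohexanediaminato]cobalt, Co(C36H52N2O2) (5 mol%), N-fluoro-2,4,6-trimethylpyridinium triflate (1.5 equiv, added over 2 h), PhSiH3 (1.5 equiv), 2,4,6-collidine (0.5 equiv), acetone, 0 °C to rt, Ar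
Reagents that add atoms: none
Why: Proposed new method: acidity-gated cobalt-hydride hydrogen-atom-transfer (MHAT)/radical-polar crossover cycloetherification of an unprotected ortho-prenyl acylphloroglucinol; the trivalent cobalt hydride (formed from the divalent cobalt salen, the N-F oxidant and PhSiH3) delivers H• to the CH end of the prenyl alkene, the tertiary radical is caught as an alkylcobalt and oxidised to the cation-like tetravalent stage, and this is displaced through a six-membered transition state by the OH para to the acetyl group, the only flanking hydroxyl that is free (pKa about 7-8, matched to collidine, pKaH 7.4, which hydrogen-bonds to it and takes its proton), whereas the ortho OH is locked in the ketone chelate without an external base, so the 6-acetyl chroman should win over the 8-acetyl isomer that strong acids co-produce; the closest known reaction type is the Co(salen)/silane/N-fluoropyridinium Markovnikov hydroalkoxylation of unactivated alkenes by alcohols, not yet shown for a trisubstituted prenyl group on a polyphenolic vinylogous acid or for a choice between two phenolic OH groups; no stereocentre is formed.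

Step 3
Reactants: 5 4-hydroxybenzaldehyde; 2 prenyl bromide (1-bromo-3-methylbut-2-ene)
Product: 6 4-hydroxy-3-(3-methylbut-2-enyl)benzaldehyde
Conditions: KOH (1.0 equiv), H2O, rt, 24 h
Reagents that add atoms: prenyl bromide, CC(C)=CCBr
Why: Ortho C-alkylation of a phenolate in water (ambident phenolate alkylation) is a known preparation of this aldehyde; the para position is blocked, and the neutral O-prenyl ether by-product is removed by extracting the phenolic product into base.

Step 4
Reactants: 4 1-(5,7-dihydroxy-2,2-dimethylchroman-6-yl)ethanone; 6 4-hydroxy-3-(3-methylbut-2-enyl)benzaldehyde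
Product: 8 (E)-1-(5,7-dihydroxy-2,2-dimethylchroman-6-yl)-3-[4-hydroxy-3-(3-methylbut-2-enyl)phenyl]prop-2-en-1-one, via aldol adduct 7 (not isolated)
Conditions: 4, LiN(SiMe3)2 (3.3 equiv), THF, -78 to 0 °C; then 6 premixed with LiN(SiMe3)2 (1.1 equiv) in THF, -78 °C to rt, 12 h; 1 M HCl to pH 4-5, 0 °C
Reagents that add atoms: none
Why: Claisen-Schmidt aldol condensation on the fully lithiated partners, in which the enolate carbon (formed last) is the most nucleophilic site of the polyanion, and the benzylic aldolate para to the oxido group loses water on acidification (E1cB, quinone-methide assisted) to give the conjugated, thermodynamically preferred E enone.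

Step 5
Reactants: 8 (E)-1-(5,7-dihydroxy-2,2-dimethylchroman-6-yl)-3-[4-hydroxy-3-(3-methylbut-2-enyl)phenyl]prop-2-en-1-one
Product: 9 1-(5,7-dihydroxy-2,2-dimethylchroman-6-yl)-3-[4-hydroxy-3-(3-methylbut-2-enyl)phenyl]propan-1-one
Conditions: H2 (1 atm), RhCl(PPh3)3 (5 mol%), toluene/EtOH 1:1, rt
Reagents that add atoms: none
Why: Homogeneous hydrogenation with RhCl(PPh3)3 is governed by steric access, so the 1,2-disubstituted enone C=C is saturated while the trisubstituted prenyl C=C, the chelated aryl ketone and the chroman stay untouched; no stereocentre is formed.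

## Compound list
1 | 2,4,6-trihydroxyacetophenone | CC(=O)c1c(O)cc(O)cc1O | starting material
2 | prenyl bromide (1-bromo-3-methylbut-2-ene) | CC(C)=CCBr | starting material
3 | 1-[2,4,6-trihydroxy-3-(3-methylbut-2-enyl)phenyl]ethanone | CC(=O)c1c(O)cc(O)c(CC=C(C)C)c1O | intermediate
4 | 1-(5,7-dihydroxy-2,2-dimethylchroman-6-yl)ethanone | CC(=O)c1c(O)cc2c(c1O)CCC(C)(C)O2 | intermediate
5 | 4-hydroxybenzaldehyde | O=Cc1ccc(O)cc1 | starting material
6 | 4-hydroxy-3-(3-methylbut-2-enyl)benzaldehyde | CC(C)=CCc1cc(C=O)ccc1O | intermediate
7 | racemic 1-(5,7-dihydroxy-2,2-dimethylchroman-6-yl)-3-hydroxy-3-[4-hydroxy-3-(3-methylbut-2-enyl)phenyl]propan-1-one (aldol adduct, not isolated) | CC(C)=CCc1cc(C(O)CC(=O)c2c(O)cc3c(c2O)CCC(C)(C)O3)ccc1O | intermediate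
8 | (E)-1-(5,7-dihydroxy-2,2-dimethylchroman-6-yl)-3-[4-hydroxy-3-(3-methylbut-2-enyl)phenyl]prop-2-en-1-one | CC(C)=CCc1cc(/C=C/C(=O)c2c(O)cc3c(c2O)CCC(C)(C)O3)ccc1O | intermediate
9 | 1-(5,7-dihydroxy-2,2-dimethylchroman-6-yl)-3-[4-hydroxy-3-(3-methylbut-2-enyl)phenyl]propan-1-one (CNP0080516.0, achiral) | CC(C)=CCc1cc(CCC(=O)c2c(O)cc3c(c2O)CCC(C)(C)O3)ccc1O | target

## Step count and risks
Total steps: 5. Longest linear sequence: 4 (steps 1, 2, 4, 5).

**Step 2 (the proposed new step).**
- Risks: hydrogen-atom transfer to the trisubstituted alkene may be slow. The N-F salt may fluorinate or oxidise the electron-rich ring. Some material may leak to the 8-acetyl isomer.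
- Fallback (known chemistry, from 1 back to 4): the C-O bond is made first by O-alkylation and the ring is then closed by a pericyclic cascade.
- 1 is alkylated at its most acidic, non-chelated 4-OH with 3-chloro-3-methylbut-1-yne (K2CO3, KI, acetone, reflux). This gives 1-[2,6-dihydroxy-4-(2-methylbut-3-yn-2-yloxy)phenyl]ethanone F1.
- Heating in N,N-diethylaniline at about 180 °C triggers the aromatic propargyl Claisen rearrangement, [1,5]-H shift and oxa-6π electrocyclisation. The ether oxygen becomes the ring oxygen, giving 1-(5,7-dihydroxy-2,2-dimethyl-2H-chromen-6-yl)ethanone F2.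
- H2, Pd/C, EtOAc then saturates the chromene to 4. This is safe because no prenyl group is present at that stage.

**Step 4.**
- Risks: the lithium 4-formylphenolate is a poor electrophile. The 2',6'-dihydroxychalcone can close to flavanones during work-up.
- Fallback (from 4 and 6 back to 9): the standard protected-chalcone strategy.
- 4 is treated with MOMCl/NaH (DMF, 0 °C) to give 1-[5,7-bis(methoxymethoxy)-2,2-dimethylchroman-6-yl]ethanone F3.
- 6 is treated with MOMCl/iPr2NEt (CH2Cl2) to give 4-(methoxymethoxy)-3-(3-methylbut-2-enyl)benzaldehyde F4.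
- KOH/EtOH condensation gives (E)-1-[5,7-bis(methoxymethoxy)-2,2-dimethylchroman-6-yl]-3-[4-(methoxymethoxy)-3-(3-methylbut-2-enyl)phenyl]prop-2-en-1-one F5.
- H2/RhCl(PPh3)3 gives 1-[5,7-bis(methoxymethoxy)-2,2-dimethylchroman-6-yl]-3-[4-(methoxymethoxy)-3-(3-methylbut-2-enyl)phenyl]propan-1-one F6.
- Brief treatment with dilute HCl in aqueous MeOH at rt frees the three phenols to give 9. At this stage flavanone closure is no longer possible.

**Step 5.**
- Risks: hydrogenation of the chelated enone may be slow. The prenyl group may be isomerised or over-reduced. Material may be lost to flavanone.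
- Fallback (from 8 to 9): change from sterically governed metal hydrogenation to polarity-governed enzymatic hydride transfer.
- Use an ene-reductase of the old yellow enzyme family with NADPH recycling (glucose/glucose dehydrogenase), or whole yeast cells, in pH 7 buffer/DMSO at 30 °C. This is a known way to turn prenylated hydroxychalcones into their dihydrochalcones.
- Only the carbonyl-activated C=C is a substrate. This fallback makes no new compound (F0).

## Further compounds
F1 | step 2 | 1-[2,6-dihydroxy-4-(2-methylbut-3-yn-2-yloxy)phenyl]ethanone | CC(=O)c1c(O)cc(OC(C)(C)C#C)cc1O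
F2 | step 2 | 1-(5,7-dihydroxy-2,2-dimethyl-2H-chromen-6-yl)ethanone | CC(=O)c1c(O)cc2c(c1O)C=CC(C)(C)O2
F3 | step 4 | 1-[5,7-bis(methoxymethoxy)-2,2-dimethylchroman-6-yl]ethanone | CC(=O)c1c(OCOC)cc2c(c1OCOC)CCC(C)(C)O2
F4 | step 4 | 4-(methoxymethoxy)-3-(3-methylbut-2-enyl)benzaldehyde | COCOc1ccc(C=O)cc1CC=C(C)C
F5 | step 4 | (E)-1-[5,7-bis(methoxymethoxy)-2,2-dimethylchroman-6-yl]-3-[4-(methoxymethoxy)-3-(3-methylbut-2-enyl)phenyl]prop-2-en-1-one | COCOc1ccc(/C=C/C(=O)c2c(OCOC)cc3c(c2OCOC)CCC(C)(C)O3)cc1CC=C(C)C
F6 | step 4 | 1-[5,7-bis(methoxymethoxy)-2,2-dimethylchroman-6-yl]-3-[4-(methoxymethoxy)-3-(3-methylbut-2-enyl)phenyl]propan-1-one | COCOc1ccc(CCC(=O)c2c(OCOC)cc3c(c2OCOC)CCC(C)(C)O3)cc1CC=C(C)C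
F0 | step 5 | none | none
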